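**Strategy.** Everything rests on cutting the C6–C7 bond, so that the complete dienyl side chain is attached last to a finished cis-fused 1,2-dioxane/γ-lactone. The step exploits two features of C6. It is bonded to peroxide oxygen O1 of the dioxane, so a ketone-derived peroxyketal can release it as a cyclic peroxycarbenium ion. It also lies 1,3 to quaternary C4, whose methyl group and lactone oxygen distinguish its two faces. In one operation a primary alkylzinc iodide carrying the C8 stereocentre and the E,E-diene is transferred to this ion, joining both fragments and creating the quaternary peroxide stereocentre. The precursor is the bicyclic 6-methoxy-4,6-dimethyl peroxyketal lactone.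

Key step: step 16

Numbering used throughout: C1 lactone carbonyl, C2 CH2, C3 peroxide-bearing CH (O2), C4 quaternary lactone carbon, C5 ring CH2, C6 quaternary peroxide carbon (O1), C7–C14 side chain, phenyl on C14. The target is (3S,4S,6R,8R,10E,12E).
Remark on the chemistry: 8 and 9 are carried as mixtures of epimers at C6, because that centre is erased when the cation forms in step 16. All peroxides are handled cold, dilute and behind a shield.

Step 1
Reactants: 1 (R)-2-methylglycidol; 2 isopropenylmagnesium bromide
Product: 3 (S)-2,4-dimethylpent-4-ene-1,2-diol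
Conditions: 2 (3 equiv), CuI (10 mol %), THF, −40 → 0 °C; aq NH4Cl
Reagents that add atoms: none
Why: Copper-catalysed Grignard opening of a 2,2-disubstituted epoxide is an SN2 attack at the unhindered CH2 terminus, so no bond to the quaternary carbon breaks and the configuration of 1 becomes that of C4 (the degenerate Payne shift of the alkoxide returns the same enantiomer).

Step 2
Reactants: 3 (S)-2,4-dimethylpent-4-ene-1,2-diol
Product: 4 (S)-2-hydroxy-2,4-dimethylpent-4-enal
Conditions: SO3·pyridine, DMSO, Et3N, CH2Cl2, 0 °C; used crude
Reagents that add atoms: none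
Why: The Parikh–Doering oxidation touches only the primary carbinol, cannot cleave the 1,2-diol as iodine(III) or periodate oxidants might, and leaves a quaternary α-carbon that cannot epimerise.

Step 3
Reactants: 4 (S)-2-hydroxy-2,4-dimethylpent-4-enal
Product: 6 (S)-5-methyl-5-(2-methylallyl)furan-2(5H)-one, via Z-enoate 5 (not isolated)
Conditions: (CF3CH2O)2P(O)CH2CO2Me, KHMDS, 18-crown-6, THF, −78 °C; then p-TsOH (cat.), CH2Cl2, rt
Reagents that add atoms: methyl bis(2,2,2-trifluoroethyl)phosphonoacetate COC(=O)CP(=O)(OCC(F)(F)F)OCC(F)(F)F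
Why: The Still–Gennari variant of the Horner–Wadsworth–Emmons reaction gives the Z-enoate 5 under kinetic control, and its ester then sits next to the tertiary hydroxyl so that acid-catalysed lactonisation closes the butenolide without touching C4.

Step 4
Reactants: 6 (S)-5-methyl-5-(2-methylallyl)furan-2(5H)-one
Product: 8 (5S)-5-(2-hydroperoxy-2-methoxypropyl)-5-methylfuran-2(5H)-one as both ketal epimers, via ketone O-oxide 7 (not isolated)
Conditions: O3/O2, CH2Cl2–MeOH, NaHCO3, −78 °C, Sudan Red 7B end point; N2 purge, cold concentration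
Reagents that add atoms: ozone [O-][O+]=O; methanol CO
Why: In this Criegee ozonolysis in a participating solvent, ozone attacks the electron-rich 1,1-disubstituted alkene far faster than the electron-poor butenolide, the primary ozonide splits into formaldehyde and the more substituted carbonyl oxide 7, and methanol traps 7 as the hydroperoxy ketal, whose new centre needs no control.

Step 5
Reactants: 8 (5S)-5-(2-hydroperoxy-2-methoxypropyl)-5-methylfuran-2(5H)-one
Product: 9 (3S,4S)-6-methoxy-4,6-dimethyl-1,2-dioxane cis-fused at C3–C4 to the γ-lactone (both C6 epimers)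
Conditions: Et2NH (0.5 equiv), CF3CH2OH, rt
Reagents that add atoms: none
Why: Amine-mediated intramolecular oxa-Michael addition of the hydroperoxide to the butenolide β-carbon (6-exo-trig) closes the dioxane, and because the short C5–C6 tether reaches C3 only on the face where it is anchored at C4, the fusion must be cis and C4 sets C3 as S.

Step 6
Reactants: 10 methyl (S)-3-hydroxy-2-methylpropanoate
Product: 11 methyl (S)-3-(tert-butyldiphenylsilyloxy)-2-methylpropanoate
Conditions: TBDPSCl, imidazole, CH2Cl2, rt
Reagents that add atoms: tert-butyldiphenylsilyl chloride CC(C)(C)[Si](Cl)(c1ccccc1)c1ccccc1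
Why: Imidazole-promoted silylation of a primary alcohol is too mild to enolise the ester, so the stereocentre is retained.

Step 7
Reactants: 11 methyl (S)-3-(tert-butyldiphenylsilyloxy)-2-methylpropanoate
Product: 12 (R)-3-(tert-butyldiphenylsilyloxy)-2-methylpropan-1-ol
Conditions: DIBAL-H (2.3 equiv), CH2Cl2, −78 → −20 °C; Rochelle salt
Reagents that add atoms: none
Why: Hydride reduction of the ester passes through the aldehyde stage faster than that stage can enolise at low temperature, so the centre is unchanged in space (the descriptor changes only through priorities).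

Step 8
Reactants: 12 (R)-3-(tert-butyldiphenylsilyloxy)-2-methylpropan-1-ol
Product: 13 (S)-tert-butyl(3-iodo-2-methylpropoxy)diphenylsilane
Conditions: PPh3, imidazole, I2, CH2Cl2, 0 °C → rt
Reagents that add atoms: iodine II
Why: Appel-type iodination is an SN2 displacement at the primary carbon and does not involve the neighbouring stereocentre.

Step 9
Reactants: 13 (S)-tert-butyl(3-iodo-2-methylpropoxy)diphenylsilane
Product: 14 (R)-tert-butyl[(2-methylpent-4-yn-1-yl)oxy]diphenylsilane
Conditions: LiC≡CH·H2NCH2CH2NH2, DMSO–THF, 0 °C → rt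
Reagents that add atoms: lithium acetylide ethylenediamine complex [Li]C#C.NCCN
Why: SN2 alkylation of lithium acetylide by a primary iodide in a dipolar aprotic medium is reliable, and the bulky diphenylsilyl ether withstands the amine.

Step 10
Reactants: 14 (R)-tert-butyl[(2-methylpent-4-yn-1-yl)oxy]diphenylsilane
Product: 16 (R,E)-tert-butyl[(5-iodo-2,4-dimethylpent-4-en-1-yl)oxy]diphenylsilane, via alkenyldimethylalane 15 (not isolated)
Conditions: AlMe3 (3 equiv), Cp2ZrCl2 (0.3 equiv), CH2Cl2, 0 °C → rt; then I2, THF, −30 °C
Reagents that add atoms: trimethylaluminium C[Al](C)C; iodine II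
Why: Zirconium-catalysed carboalumination adds methyl and aluminium syn with aluminium on the terminal carbon, and iodinolysis with retention fixes the E geometry of the C10=C11 alkene.

Step 11
Reactants: 17 benzyl bromide; 18 1-propynylmagnesium bromide
Product: 19 but-2-yn-1-ylbenzene (1-phenyl-2-butyne)
Conditions: CuBr·SMe2 (5 mol %), THF, 0 → 50 °C
Reagents that add atoms: none
Why: Copper-catalysed cross-coupling of an alkynyl Grignard reagent with a benzylic bromide is a direct substitution, and the weakly basic acetylide does not isomerise the product to the allene.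

Step 12
Reactants: 19 but-2-yn-1-ylbenzene; 16 (R,E)-tert-butyl[(5-iodo-2,4-dimethylpent-4-en-1-yl)oxy]diphenylsilane
Product: 22 (R,4E,6E)-tert-butyl[(2,4,6-trimethyl-8-phenylocta-4,6-dien-1-yl)oxy]diphenylsilane, via alkenylzirconocene chloride 20 (not isolated), via alkenylzinc chloride 21 (not isolated)
Conditions: 19 (1.5 equiv), Cp2Zr(H)Cl (slight excess over 19), THF, rt → 45 °C; ZnCl2, 0 °C; then 16, Pd(PPh3)4 (5 mol %), rt
Reagents that add atoms: none
Why: Syn-hydrozirconation puts zirconium on the less hindered methyl-bearing carbon (a little excess hydride and gentle warming let the regioisomers equilibrate towards it), transmetalation to zinc overcomes the sluggishness of trisubstituted alkenylzirconocenes, and the Negishi coupling joins the two sp2 carbons with retention, so both alkenes are E.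

Step 13
Reactants: 22 (R,4E,6E)-tert-butyl[(2,4,6-trimethyl-8-phenylocta-4,6-dien-1-yl)oxy]diphenylsilane
Product: 23 (R,4E,6E)-2,4,6-trimethyl-8-phenylocta-4,6-dien-1-ol
Conditions: TBAF, THF, rt
Reagents that add atoms: none
Why: Fluoride-induced desilylation is not basic enough to move the diene into conjugation with the phenyl ring.

Step 14
Reactants: 23 (R,4E,6E)-2,4,6-trimethyl-8-phenylocta-4,6-dien-1-ol
Product: 24 [(2E,4E,7R)-8-iodo-3,5,7-trimethylocta-2,4-dien-1-yl]benzene
Conditions: PPh3, imidazole, I2 (premixed), CH2Cl2, 0 °C, dark; then 23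
Reagents that add atoms: iodine II
Why: Appel iodination with the preformed phosphonium iodide displaces only the primary hydroxyl and leaves no free iodine to isomerise the diene.

Step 15
Reactants: 24 [(2E,4E,7R)-8-iodo-3,5,7-trimethylocta-2,4-dien-1-yl]benzene
Product: 25 [(R,4E,6E)-2,4,6-trimethyl-8-phenylocta-4,6-dien-1-yl]zinc iodide (titrated solution)
Conditions: Zn dust (activated with BrCH2CH2Br and TMSCl), THF, 40 °C; filtered, THF removed in vacuo, taken up in CH2Cl2
Reagents that add atoms: zinc [Zn]
Why: Direct oxidative insertion of activated zinc into a primary C–I bond tolerates alkenes, the transient 4-pentenyl-type radical has no fast cyclisation mode, and the β-stereocentre is not involved.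

Step 16
Reactants: 9 (3S,4S)-6-methoxy-4,6-dimethyl peroxyketal lactone; 25 [(R,4E,6E)-2,4,6-trimethyl-8-phenylocta-4,6-dien-1-yl]zinc iodide
Product: 27 CNP0272658.1 (3S,4S,6R,8R,10E,12E), via peroxycarbenium triflate 26 (not isolated)
Conditions: 9, 25 (2 equiv), 2,6-di-tert-butyl-4-methylpyridine (0.3 equiv), CH2Cl2, −78 °C; TMSOTf (1.3 equiv) added slowly, −78 → −40 °C; aq NaHCO3
Reagents that add atoms: none
Why: Proposed new method: TMSOTf silylates the methoxy oxygen of either C6 epimer of 9 and expels MeOSiMe3 to give the single 1,2-dioxan-3-ylium ion 26, whose C6 is attacked by the polarised primary C–Zn σ-bond of 25 in an SE2-type alkyl transfer that forms C6–C7, and no ring is closed because the bicycle is already complete. The closest known reaction types are the Hosomi–Sakurai and Mukaiyama-type additions of allylsilanes and enol silanes to cyclic peroxycarbenium ions from 3-alkoxy-1,2-dioxanes and 1,2-dioxolanes, and the silyl-triflate-promoted addition of alkylzinc reagents to oxocarbenium ions from acetals and α-acetoxy ethers, so what is new is the pairing of an sp3 organozinc with a peroxide-stabilised cation. C4 controls the new stereocentre C6: in the favoured half-chair of 26 the C4 methyl is pseudoequatorial and the C4–O(lactone) bond pseudoaxial (also the electrostatically better arrangement), so axial, chair-forming attack comes from the face syn to that oxygen and places C7 cis to the lactone oxygen and the C6 methyl cis to the C4 methyl (6R), whereas the other face needs a twist-boat or a half-chair with a syn-axial C4 methyl. The step needs C–OMe rather than O–O ionisation, which the fully substituted, doubly oxygenated C6 secures, and C–Zn rather than diene attack, which is favoured because an unhindered CH2 reaches the crowded cation more easily than the CH termini of two trisubstituted alkenes. The lactone and the dialkyl peroxide are poor partners for an alkylzinc halide at −78 °C, and C3, C4 and C8 take no part.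

Compound list
1 | (R)-2-methylglycidol | OC[C@]1(C)CO1 | starting material
2 | isopropenylmagnesium bromide | CC(=C)[Mg]Br | starting material
3 | (S)-2,4-dimethylpent-4-ene-1,2-diol | C=C(C)C[C@](C)(O)CO | intermediate
4 | (S)-2-hydroxy-2,4-dimethylpent-4-enal | C=C(C)C[C@](C)(O)C=O | intermediate
5 | methyl (S,Z)-4-hydroxy-4,6-dimethylhepta-2,6-dienoate | C=C(C)C[C@](C)(O)/C=C\C(=O)OC | intermediate
6 | (S)-5-methyl-5-(2-methylallyl)furan-2(5H)-one | C=C(C)C[C@]1(C)OC(=O)C=C1 | intermediate
7 | ketone O-oxide (carbonyl oxide) of the side-arm methyl ketone | CC(=[O+][O-])C[C@]1(C)OC(=O)C=C1 | intermediate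
8 | (5S)-5-(2-hydroperoxy-2-methoxypropyl)-5-methylfuran-2(5H)-one, both ketal epimers | COC(C)(OO)C[C@]1(C)OC(=O)C=C1 | intermediate
9 | (4aS,7aS)-3-methoxy-3,4a-dimethyltetrahydrofuro[3,2-c][1,2]dioxin-6-one, both C6 epimers | COC1(C)C[C@]2(C)OC(=O)C[C@@H]2OO1 | intermediate
10 | methyl (S)-3-hydroxy-2-methylpropanoate | COC(=O)[C@@H](C)CO | starting material
11 | methyl (S)-3-(tert-butyldiphenylsilyloxy)-2-methylpropanoate | COC(=O)[C@@H](C)CO[Si](c1ccccc1)(c1ccccc1)C(C)(C)C | intermediate
12 | (R)-3-(tert-butyldiphenylsilyloxy)-2-methylpropan-1-ol | OC[C@@H](C)CO[Si](c1ccccc1)(c1ccccc1)C(C)(C)C | intermediate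
13 | (S)-tert-butyl(3-iodo-2-methylpropoxy)diphenylsilane | IC[C@@H](C)CO[Si](c1ccccc1)(c1ccccc1)C(C)(C)C | intermediate
14 | (R)-tert-butyl[(2-methylpent-4-yn-1-yl)oxy]diphenylsilane | C#CC[C@@H](C)CO[Si](c1ccccc1)(c1ccccc1)C(C)(C)C | intermediate
15 | (E)-alkenyldimethylalane from 14 | C[Al](C)/C=C(\C)C[C@@H](C)CO[Si](c1ccccc1)(c1ccccc1)C(C)(C)C | intermediate
16 | (R,E)-tert-butyl[(5-iodo-2,4-dimethylpent-4-en-1-yl)oxy]diphenylsilane | I/C=C(\C)C[C@@H](C)CO[Si](c1ccccc1)(c1ccccc1)C(C)(C)C | intermediate
17 | benzyl bromide | BrCc1ccccc1 | starting material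
18 | 1-propynylmagnesium bromide | CC#C[Mg]Br | starting material
19 | but-2-yn-1-ylbenzene | CC#CCc1ccccc1 | intermediate
20 | (E)-(4-phenylbut-2-en-2-yl)zirconocene chloride (Cp rings drawn σ-bonded) | C/C(=C\Cc1ccccc1)[Zr](Cl)(C1C=CC=C1)C1C=CC=C1 | intermediate
21 | (E)-(4-phenylbut-2-en-2-yl)zinc chloride | C/C(=C\Cc1ccccc1)[Zn]Cl | intermediate
22 | (R,4E,6E)-tert-butyl[(2,4,6-trimethyl-8-phenylocta-4,6-dien-1-yl)oxy]diphenylsilane | CC(=C\Cc1ccccc1)/C=C(\C)C[C@@H](C)CO[Si](c1ccccc1)(c1ccccc1)C(C)(C)C | intermediate
23 | (R,4E,6E)-2,4,6-trimethyl-8-phenylocta-4,6-dien-1-ol | CC(=C\Cc1ccccc1)/C=C(\C)C[C@@H](C)CO | intermediate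
24 | [(2E,4E,7R)-8-iodo-3,5,7-trimethylocta-2,4-dien-1-yl]benzene | CC(=C\Cc1ccccc1)/C=C(\C)C[C@@H](C)CI | intermediate
25 | [(R,4E,6E)-2,4,6-trimethyl-8-phenylocta-4,6-dien-1-yl]zinc iodide | CC(=C\Cc1ccccc1)/C=C(\C)C[C@@H](C)C[Zn]I | intermediate
26 | bicyclic 1,2-dioxan-3-ylium (peroxycarbenium) triflate | CC=1C[C@]2(C)OC(=O)C[C@@H]2O[O+]=1.[O-]S(=O)(=O)C(F)(F)F | intermediate
27 | CNP0272658.1, (3S,4S,6R,8R,10E,12E) | CC(=C\Cc1ccccc1)/C=C(\C)C[C@@H](C)C[C@]1(C)C[C@]2(C)OC(=O)C[C@@H]2OO1 | target

Total step count: 16. Longest linear sequence: 10 steps (10 → 27 through steps 6–10 and 12–16).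

Steps most likely to fail

1. Step 16 (the step with the new-method label).
- **What may go wrong:** the diene of the zinc reagent or of the product may intercept the cation. Zinc or iodide may cleave the O–O bond reductively. The Lewis acid may trigger heterolytic O–O fragmentation. Facial selectivity at C6 may be poor.
- **Fallback (known chemistry, sets out from 9 and returns at 27):** the σ-nucleophile is replaced by a π-nucleophile of the class already proven on cyclic peroxycarbenium ions, and the diene is completed afterwards. Commercial 2-(chloromethyl)allyltrimethylsilane is coupled with ethynylmagnesium bromide under copper(I) catalysis to trimethyl(2-methylidenepent-4-yn-1-yl)silane F1. Zirconium-catalysed carboalumination as in step 10 gives the alkenyldimethylalane F2 and, with one equivalent of iodine at −78 °C, (E)-(5-iodo-4-methyl-2-methylidenepent-4-en-1-yl)trimethylsilane F3. Hosomi–Sakurai reaction of F3 with 9 (TMSOTf, CH2Cl2, −78 °C, through 26) should give the 8-methylidene vinyl iodide F4 with the same facial preference at C6. Diimide (dipotassium azodicarboxylate, AcOH, 0 °C) spares O–O bonds and trisubstituted alkenes and should reduce only the 1,1-disubstituted alkene. It gives the (8R)-vinyl iodide F5 together with its (8S)-epimer F6.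
- **Price of this detour:** C8 is no longer drawn from the chiral pool, so F6 has to be removed by chromatography. Negishi coupling of F5 with 21 (Pd(PPh3)4, THF, rt), a palladium coupling of a kind that 1,2-dioxanes tolerate, then gives 27.

2. Step 12.
- **What may go wrong:** hydrozirconation may discriminate poorly between the methyl- and the benzyl-bearing alkyne carbon. The hindered alkenyl metal may also couple so slowly that homocoupling or reduction of the iodide competes.
- **Fallback (sets out from 16 and 17, returns at 22):** the regiochemistry is fixed by carbometalation of a terminal alkyne instead. Sonogashira coupling of 16 with trimethylsilylacetylene (PdCl2(PPh3)2, CuI, Et3N) gives the silylated enyne F7. K2CO3 in MeOH frees the terminal enyne F8. Zirconium-catalysed carboalumination places methyl on C12 and aluminium on C13 in the dienyldimethylalane F9. Palladium-catalysed coupling of F9 with benzyl bromide 17 then delivers 22 with both alkenes E.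

3. Step 4.
- **What may go wrong:** ozone may over-oxidise the butenolide. The primary ozonide may fragment in the unwanted sense, to the ketone and formaldehyde O-oxide. The hydroperoxy ketal may decay on handling.
- **Fallback (sets out from 6, returns at 8):** the hydroperoxy ketal is built from the ketone rather than from a carbonyl oxide. Lemieux–Johnson cleavage (OsO4 cat., NaIO4, 2,6-lutidine, dioxane–H2O) of the electron-rich alkene gives (S)-5-methyl-5-(2-oxopropyl)furan-2(5H)-one F10. Acid-catalysed hydroperoxyketalisation of F10 (urea–hydrogen peroxide, Sc(OTf)3 cat., MeOH, rt) gives 8.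

Further compounds
F1 | step 16 | trimethyl(2-methylidenepent-4-yn-1-yl)silane | C#CCC(=C)C[Si](C)(C)C
F2 | step 16 | (E)-alkenyldimethylalane from F1 | C[Al](C)/C=C(\C)CC(=C)C[Si](C)(C)C
F3 | step 16 | (E)-(5-iodo-4-methyl-2-methylidenepent-4-en-1-yl)trimethylsilane | I/C=C(\C)CC(=C)C[Si](C)(C)C
F4 | step 16 | 8-methylidene vinyl iodide of the bicycle | I/C=C(\C)CC(=C)C[C@]1(C)C[C@]2(C)OC(=O)C[C@@H]2OO1
F5 | step 16 | (8R)-vinyl iodide of the bicycle | I/C=C(\C)C[C@@H](C)C[C@]1(C)C[C@]2(C)OC(=O)C[C@@H]2OO1
F6 | step 16 | (8S)-epimer of F5 | I/C=C(\C)C[C@H](C)C[C@]1(C)C[C@]2(C)OC(=O)C[C@@H]2OO1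
F7 | step 12 | silylated (E)-enyne silyl ether | C[Si](C)(C)C#C/C=C(\C)C[C@@H](C)CO[Si](c1ccccc1)(c1ccccc1)C(C)(C)C
F8 | step 12 | terminal (E)-enyne silyl ether | C#C/C=C(\C)C[C@@H](C)CO[Si](c1ccccc1)(c1ccccc1)C(C)(C)C
F9 | step 12 | (E,E)-dienyldimethylalane | C[Al](C)/C=C(C)/C=C(\C)C[C@@H](C)CO[Si](c1ccccc1)(c1ccccc1)C(C)(C)C
F10 | step 4 | (S)-5-methyl-5-(2-oxopropyl)furan-2(5H)-one | CC(=O)C[C@]1(C)OC(=O)C=C1
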